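**Retrosynthetic overview**

1. The target comes from acetylation of the C12 tertiary alcohol; C7=C8 comes from aldol condensation of a C8 enolate with methyl (E)-7-oxohept-5-enoate, itself made by cross-metathesis of methyl hex-5-enoate.
2. The (S)-2-chloro-4-silyloxy-4-octenylcyclopent-2-enone comes from hydride reduction at C11 with 1,3-carbonyl transposition, after C10 chlorination of a 3-methoxy enone (the C9/C11 1,3-dione oxidation level).
3. Feature: in the five-membered ring C8–C12, carbinol C12 is bonded to C11, the electrophilic beta-carbon of the C9-keto/C10-chloro enone. Once C11 is read as a ketone, C11(=O)–C12(OH) is an alpha-ketol, so C11–C12 is cut by an umpolung (benzoin) disconnection.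
4. Ring formation: the only ring (C8–C12) is closed by a carbene-catalysed asymmetric crossed benzoin of an achiral keto aldehyde (C11 aldehyde, C12 ketone, C9 dioxolane); the same step sets C12, the only stereocentre.
5. The keto aldehyde comes from the methyl acetoacetate dianion (C8–C11) and (Z)-non-3-enal (C12–C20), followed by C9 ketalisation, ester reduction and a double oxidation.

Key step: step 8

Remark on the chemistry: prostanoid numbering is used for positions (C1 ester carbon, ring C8–C12, C20 chain end). The sense of induction of the triazolium salt cannot be fixed on paper for this all-aliphatic substrate; both enantiomers are commercially available, and a first run shows which one delivers the drawn configuration.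

**Route**

Step 1
Reactants: 1 (Z)-non-3-en-1-ol
Product: 2 (Z)-non-3-enal
Conditions: DMP, NaHCO3, CH2Cl2, 0 °C to rt; crude product used at once
Reagents that add atoms: none
Why: Dess–Martin oxidation is neutral and fast, so the skipped Z-alkene of the beta,gamma-unsaturated aldehyde is not drawn into conjugation when the product is kept cold and used directly.

Step 2
Reactants: 3 methyl acetoacetate; 2 (Z)-non-3-enal
Product: 5 methyl (Z)-5-hydroxy-3-oxotridec-7-enoate (racemic), via acetoacetate dianion 4 (not isolated)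
Conditions: NaH, THF, 0 °C; n-BuLi, 0 °C; then 2, −78 °C; aq. NH4Cl
Reagents that add atoms: none
Why: Weiler dianion aldol addition, in which the more reactive terminal carbanion adds to the aldehyde at −78 °C faster than it deprotonates it and joins C8 to C12; the new carbinol centre is racemic and is later oxidised away.

Step 3
Reactants: 5 methyl (Z)-5-hydroxy-3-oxotridec-7-enoate
Product: 6 methyl (Z)-5-[(tert-butyldimethylsilyl)oxy]-3-oxotridec-7-enoate (racemic)
Conditions: TBSCl, imidazole, DMF, 0 °C to rt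
Reagents that add atoms: tert-butyldimethylsilyl chloride, CC(C)(C)[Si](C)(C)Cl
Why: Standard silylation of the secondary alcohol blocks lactonisation onto the ester and retro-aldol cleavage in the following steps; any silyl enol ether of the keto ester is hydrolysed on work-up.

Step 4
Reactants: 6 methyl (Z)-5-[(tert-butyldimethylsilyl)oxy]-3-oxotridec-7-enoate
Product: 7 methyl 2-{2-[(Z)-2-[(tert-butyldimethylsilyl)oxy]dec-4-en-1-yl]-1,3-dioxolan-2-yl}acetate (racemic)
Conditions: Me3SiOCH2CH2OSiMe3, Me3SiOTf (cat.), CH2Cl2, −78 to −20 °C; pyridine quench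
Reagents that add atoms: 1,2-bis(trimethylsilyloxy)ethane, C[Si](C)(C)OCCO[Si](C)(C)C
Why: Noyori ketalisation converts the only ketone (C9) into the dioxolane under aprotic low-temperature conditions that leave the beta-silyloxy group, the ester and the alkene untouched.

Step 5
Reactants: 7 methyl 2-{2-[(Z)-2-[(tert-butyldimethylsilyl)oxy]dec-4-en-1-yl]-1,3-dioxolan-2-yl}acetate
Product: 8 2-{2-[(Z)-2-[(tert-butyldimethylsilyl)oxy]dec-4-en-1-yl]-1,3-dioxolan-2-yl}ethan-1-ol (racemic)
Conditions: LiAlH4, THF, 0 °C; H2O/NaOH work-up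
Reagents that add atoms: none
Why: Hydride reduction of the ester gives the primary alcohol at C11, while the ketal, the silyl ether and the isolated alkene are inert to LiAlH4.

Step 6
Reactants: 8 2-{2-[(Z)-2-[(tert-butyldimethylsilyl)oxy]dec-4-en-1-yl]-1,3-dioxolan-2-yl}ethan-1-ol
Product: 9 (Z)-1-[2-(2-hydroxyethyl)-1,3-dioxolan-2-yl]dec-4-en-2-ol (racemic)
Conditions: Bu4NF, THF, rt
Reagents that add atoms: none
Why: Fluoride desilylation frees the C12 hydroxyl; it is placed after the ester reduction so that this hydroxyl cannot lactonise.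

Step 7
Reactants: 9 (Z)-1-[2-(2-hydroxyethyl)-1,3-dioxolan-2-yl]dec-4-en-2-ol
Product: 10 2-{2-[(Z)-2-oxodec-4-en-1-yl]-1,3-dioxolan-2-yl}acetaldehyde
Conditions: (COCl)2, DMSO, CH2Cl2, −78 °C; then i-Pr2NEt, −78 to −40 °C; cold pH 7 buffer; used at once
Reagents that add atoms: none
Why: Swern oxidation activates both hydroxyls as alkoxysulfonium ions before base is added, so aldehyde and ketone are released together and the hydroxy aldehyde cannot close to a lactol and over-oxidise to the lactone; the hindered amine and cold buffered quench limit alkene migration and beta-elimination of the ketal.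

Step 8
Reactants: 10 2-{2-[(Z)-2-oxodec-4-en-1-yl]-1,3-dioxolan-2-yl}acetaldehyde
Product: 11 (S)-8-hydroxy-8-[(Z)-oct-2-en-1-yl]-1,4-dioxaspiro[4.4]nonan-7-one
Conditions: cis-2-(pentafluorophenyl)-5a,10b-dihydro-4H,6H-indeno[2,1-b][1,2,4]triazolo[4,3-d][1,4]oxazin-2-ium tetrafluoroborate (10 mol %, whichever enantiomer leads to (S)-11), i-Pr2NEt (10 mol %), toluene, 0.02 M, rt
Reagents that add atoms: none
Why: The triazolylidene freed by the amine adds to the unhindered C11 aldehyde and proton transfer gives the enaminol (Breslow intermediate), whose C11 is now nucleophilic; it attacks the C12 ketone and release of the carbene leaves the C11 ketone next to the C12 tertiary alcohol, which is the intramolecular crossed aldehyde–ketone benzoin reaction, a known carbene-catalysed route to cyclic tertiary alpha-ketols. The single ring C8–C12 is closed by forming C11–C12 in a 5-exo-trig mode. C12, the only stereocentre, is set by the catalyst: the fused indane shields one face of the enaminol and the enaminol O–H hydrogen-bonds to the ketone oxygen, so the ketone presents one face with its free octenyl arm turned away from the N-aryl group, the other arm being held in the forming ring. Chemoselectivity follows from the substrate, since only C11 carries the formyl hydrogen needed to make the acyl anion equivalent and the ketone can act only as acceptor, while the gem-dioxygenated C9 in the three-atom tether favours cyclisation over intermolecular benzoin (helped by dilution) and blocks 1,3-dicarbonyl enolisation. The base is kept weak and substoichiometric so that aldol closure through the C13 enolate, migration of the C14=C15 alkene into conjugation and beta-elimination of the ketal do not compete; once C12 is quaternary the skipped alkene is no longer at risk.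

Step 9
Reactants: 11 (S)-8-hydroxy-8-[(Z)-oct-2-en-1-yl]-1,4-dioxaspiro[4.4]nonan-7-one
Product: 12 (S)-8-[(tert-butyldimethylsilyl)oxy]-8-[(Z)-oct-2-en-1-yl]-1,4-dioxaspiro[4.4]nonan-7-one
Conditions: TBSOTf, 2,6-lutidine, CH2Cl2, −78 to 0 °C
Reagents that add atoms: tert-butyldimethylsilyl trifluoromethanesulfonate, CC(C)(C)[Si](C)(C)OS(=O)(=O)C(F)(F)F
Why: Silyl triflate with 2,6-lutidine is the standard silylation for a hindered tertiary alcohol; the ether shuts off alpha-ketol rearrangement and retro-aldol pathways and survives every step up to the final deprotection.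

Step 10
Reactants: 12 (S)-8-[(tert-butyldimethylsilyl)oxy]-8-[(Z)-oct-2-en-1-yl]-1,4-dioxaspiro[4.4]nonan-7-one
Product: 13 (S)-5-[(tert-butyldimethylsilyl)oxy]-3-methoxy-5-[(Z)-oct-2-en-1-yl]cyclopent-2-en-1-one
Conditions: (1S)-(+)-10-camphorsulfonic acid (10 mol %), MeOH, rt to 40 °C; Et3N quench
Reagents that add atoms: methanol, CO
Why: Acid-catalysed transacetalisation–elimination of a beta-keto ketal to a vinylogous ester, in which the dioxolane opens toward the C11 carbonyl and methanol as solvent exchanges the hydroxyethyl group, so the ether oxygen sits on C9 exactly where the ketal was and no choice between the two dione oxygens arises; any dioxolane already opened during silylation converges on the same product.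

Step 11
Reactants: 13 (S)-5-[(tert-butyldimethylsilyl)oxy]-3-methoxy-5-[(Z)-oct-2-en-1-yl]cyclopent-2-en-1-one
Product: 14 (S)-5-[(tert-butyldimethylsilyl)oxy]-2-chloro-3-methoxy-5-[(Z)-oct-2-en-1-yl]cyclopent-2-en-1-one
Conditions: NCS, CH2Cl2, 0 °C to rt, dark
Reagents that add atoms: N-chlorosuccinimide, O=C1CCC(=O)N1Cl
Why: Electrophilic chlorination of a 3-alkoxy enone at its nucleophilic alpha-carbon (C10); the isolated Z-alkene does not react with NCS under neutral, non-radical conditions.

Step 12
Reactants: 14 (S)-5-[(tert-butyldimethylsilyl)oxy]-2-chloro-3-methoxy-5-[(Z)-oct-2-en-1-yl]cyclopent-2-en-1-one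
Product: 16 (S)-4-[(tert-butyldimethylsilyl)oxy]-2-chloro-4-[(Z)-oct-2-en-1-yl]cyclopent-2-en-1-one, via allylic alcohol 15 (not isolated)
Conditions: i-Bu2AlH, CH2Cl2, −78 °C; then 1 M HCl, THF, 0 °C to rt
Reagents that add atoms: water, O
Why: Stork–Danheiser 1,3-carbonyl transposition, in which i-Bu2AlH adds 1,2 to the C11 carbonyl and aqueous acid then hydrolyses the chloro enol ether with loss of the C11 hydroxyl, leaving the ketone at C9, the alkene at C10=C11 and chlorine on C10; the transient C11 carbinol centre is destroyed and the tertiary TBS ether withstands dilute HCl.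

Step 13
Reactants: 17 methyl hex-5-enoate; 18 (E)-but-2-enal
Product: 19 methyl (E)-7-oxohept-5-enoate
Conditions: 18 (5 equiv), second-generation Hoveyda–Grubbs catalyst [RuCl2(=CH-C6H4-2-O-i-Pr)(1,3-dimesitylimidazolidin-2-ylidene), C31H38Cl2N2ORu] (3 mol %), CH2Cl2, 40 °C
Reagents that add atoms: none
Why: Olefin cross-metathesis of a terminal alkene with an excess of an electron-poor enal is selective for the cross product and gives the E enal, with propene lost.

Step 14
Reactants: 16 (S)-4-[(tert-butyldimethylsilyl)oxy]-2-chloro-4-[(Z)-oct-2-en-1-yl]cyclopent-2-en-1-one; 19 methyl (E)-7-oxohept-5-enoate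
Product: 21 methyl (E)-7-{(2S)-2-[(tert-butyldimethylsilyl)oxy]-4-chloro-2-[(Z)-oct-2-en-1-yl]-5-oxocyclopent-3-en-1-yl}-7-hydroxyhept-5-enoate (mixture of diastereomers at C7 and C8), via lithium enolate 20 (not isolated)
Conditions: LiN(i-Pr)2, THF, −78 °C; then 19, −78 °C; aq. NH4Cl
Reagents that add atoms: none
Why: Aldol addition in which kinetic enolisation can occur only at C8 (C12 is quaternary, C11 vinylic), the cross-conjugated lithium dienolate does not expel the C12 silyloxy group because that would give a cyclopentadienone, and the enolate adds 1,2 to the enal at −78 °C; the two new centres at C7 and C8 are removed in the next step.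

Step 15
Reactants: 21 methyl (E)-7-{(2S)-2-[(tert-butyldimethylsilyl)oxy]-4-chloro-2-[(Z)-oct-2-en-1-yl]-5-oxocyclopent-3-en-1-yl}-7-hydroxyhept-5-enoate
Product: 23 methyl (5E,7E)-7-{(2R)-2-[(tert-butyldimethylsilyl)oxy]-4-chloro-2-[(Z)-oct-2-en-1-yl]-5-oxocyclopent-3-en-1-ylidene}hept-5-enoate, via aldol mesylate 22 (not isolated)
Conditions: MsCl, Et3N, CH2Cl2, −20 °C to rt
Reagents that add atoms: none
Why: Aldol dehydration by mesylation of the secondary allylic alcohol and E1cB elimination through the C8 enolate gives the cross-conjugated dienone, the 7E isomer (C6 anti to the C9 carbonyl) being expected to predominate as in related 2-alkylidenecyclopentenones, while the E geometry at C5=C6 comes unchanged from 19.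

Step 16
Reactants: 23 methyl (5E,7E)-7-{(2R)-2-[(tert-butyldimethylsilyl)oxy]-4-chloro-2-[(Z)-oct-2-en-1-yl]-5-oxocyclopent-3-en-1-ylidene}hept-5-enoate
Product: 24 methyl (5E,7E)-7-{(2R)-4-chloro-2-hydroxy-2-[(Z)-oct-2-en-1-yl]-5-oxocyclopent-3-en-1-ylidene}hept-5-enoate
Conditions: 48% aq. HF, MeCN, 0 °C to rt
Reagents that add atoms: none
Why: HF desilylation cleaves the hindered tertiary Si–O bond slowly but cleanly, the chloro dienone and the methyl ester tolerate the weakly acidic medium, and aqueous HF is too weak an acid to ionise the C12–O bond, so C12 keeps its configuration.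

Step 17
Reactants: 24 methyl (5E,7E)-7-{(2R)-4-chloro-2-hydroxy-2-[(Z)-oct-2-en-1-yl]-5-oxocyclopent-3-en-1-ylidene}hept-5-enoate
Product: 25 methyl (5E,7E)-7-{(2R)-2-acetoxy-4-chloro-2-[(Z)-oct-2-en-1-yl]-5-oxocyclopent-3-en-1-ylidene}hept-5-enoate
Conditions: Ac2O, 4-(dimethylamino)pyridine, Et3N, CH2Cl2, rt
Reagents that add atoms: acetic anhydride, CC(=O)OC(C)=O
Why: DMAP-catalysed acetylation through the N-acetylpyridinium ion esterifies the hindered tertiary alcohol on oxygen without breaking the C12–O bond, giving the target with C12 unchanged.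

**Compound list**

1 | (Z)-non-3-en-1-ol | CCCCC/C=C\CCO | starting material
2 | (Z)-non-3-enal | CCCCC/C=C\CC=O | intermediate
3 | methyl acetoacetate | COC(=O)CC(C)=O | starting material
4 | sodium lithium dianion of methyl acetoacetate | [Na+].[Li+].C=C([O-])C=C([O-])OC | intermediate
5 | methyl (Z)-5-hydroxy-3-oxotridec-7-enoate (racemic) | CCCCC/C=C\CC(O)CC(=O)CC(=O)OC | intermediate
6 | methyl (Z)-5-[(tert-butyldimethylsilyl)oxy]-3-oxotridec-7-enoate (racemic) | CCCCC/C=C\CC(O[Si](C)(C)C(C)(C)C)CC(=O)CC(=O)OC | intermediate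
7 | methyl 2-{2-[(Z)-2-[(tert-butyldimethylsilyl)oxy]dec-4-en-1-yl]-1,3-dioxolan-2-yl}acetate (racemic) | CCCCC/C=C\CC(O[Si](C)(C)C(C)(C)C)CC1(CC(=O)OC)OCCO1 | intermediate
8 | 2-{2-[(Z)-2-[(tert-butyldimethylsilyl)oxy]dec-4-en-1-yl]-1,3-dioxolan-2-yl}ethan-1-ol (racemic) | CCCCC/C=C\CC(O[Si](C)(C)C(C)(C)C)CC1(CCO)OCCO1 | intermediate
9 | (Z)-1-[2-(2-hydroxyethyl)-1,3-dioxolan-2-yl]dec-4-en-2-ol (racemic) | CCCCC/C=C\CC(O)CC1(CCO)OCCO1 | intermediate
10 | 2-{2-[(Z)-2-oxodec-4-en-1-yl]-1,3-dioxolan-2-yl}acetaldehyde | CCCCC/C=C\CC(=O)CC1(CC=O)OCCO1 | intermediate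
11 | (S)-8-hydroxy-8-[(Z)-oct-2-en-1-yl]-1,4-dioxaspiro[4.4]nonan-7-one | CCCCC/C=C\C[C@@]1(O)C(=O)CC2(OCCO2)C1 | intermediate
12 | (S)-8-[(tert-butyldimethylsilyl)oxy]-8-[(Z)-oct-2-en-1-yl]-1,4-dioxaspiro[4.4]nonan-7-one | CCCCC/C=C\C[C@@]1(O[Si](C)(C)C(C)(C)C)C(=O)CC2(OCCO2)C1 | intermediate
13 | (S)-5-[(tert-butyldimethylsilyl)oxy]-3-methoxy-5-[(Z)-oct-2-en-1-yl]cyclopent-2-en-1-one | CCCCC/C=C\C[C@@]1(O[Si](C)(C)C(C)(C)C)C(=O)C=C(OC)C1 | intermediate
14 | (S)-5-[(tert-butyldimethylsilyl)oxy]-2-chloro-3-methoxy-5-[(Z)-oct-2-en-1-yl]cyclopent-2-en-1-one | CCCCC/C=C\C[C@@]1(O[Si](C)(C)C(C)(C)C)C(=O)C(Cl)=C(OC)C1 | intermediate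
15 | (5S)-5-[(tert-butyldimethylsilyl)oxy]-2-chloro-3-methoxy-5-[(Z)-oct-2-en-1-yl]cyclopent-2-en-1-ol (both C1 epimers) | CCCCC/C=C\C[C@@]1(O[Si](C)(C)C(C)(C)C)C(O)C(Cl)=C(OC)C1 | intermediate
16 | (S)-4-[(tert-butyldimethylsilyl)oxy]-2-chloro-4-[(Z)-oct-2-en-1-yl]cyclopent-2-en-1-one | CCCCC/C=C\C[C@@]1(O[Si](C)(C)C(C)(C)C)C=C(Cl)C(=O)C1 | intermediate
17 | methyl hex-5-enoate | C=CCCCC(=O)OC | starting material
18 | (E)-but-2-enal | C/C=C/C=O | starting material
19 | methyl (E)-7-oxohept-5-enoate | O=C/C=C/CCCC(=O)OC | intermediate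
20 | lithium enolate of 16 (C8=C9 enolate) | [Li+].CCCCC/C=C\C[C@@]1(O[Si](C)(C)C(C)(C)C)C=C(Cl)C([O-])=C1 | intermediate
21 | methyl (E)-7-{(2S)-2-[(tert-butyldimethylsilyl)oxy]-4-chloro-2-[(Z)-oct-2-en-1-yl]-5-oxocyclopent-3-en-1-yl}-7-hydroxyhept-5-enoate (diastereomers at C7 and C8) | CCCCC/C=C\C[C@@]1(O[Si](C)(C)C(C)(C)C)C=C(Cl)C(=O)C1C(O)/C=C/CCCC(=O)OC | intermediate
22 | methyl (E)-7-{(2S)-2-[(tert-butyldimethylsilyl)oxy]-4-chloro-2-[(Z)-oct-2-en-1-yl]-5-oxocyclopent-3-en-1-yl}-7-(methanesulfonyloxy)hept-5-enoate | CCCCC/C=C\C[C@@]1(O[Si](C)(C)C(C)(C)C)C=C(Cl)C(=O)C1C(OS(C)(=O)=O)/C=C/CCCC(=O)OC | intermediate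
23 | methyl (5E,7E)-7-{(2R)-2-[(tert-butyldimethylsilyl)oxy]-4-chloro-2-[(Z)-oct-2-en-1-yl]-5-oxocyclopent-3-en-1-ylidene}hept-5-enoate | CCCCC/C=C\C[C@@]1(O[Si](C)(C)C(C)(C)C)C=C(Cl)C(=O)/C1=C/C=C/CCCC(=O)OC | intermediate
24 | methyl (5E,7E)-7-{(2R)-4-chloro-2-hydroxy-2-[(Z)-oct-2-en-1-yl]-5-oxocyclopent-3-en-1-ylidene}hept-5-enoate | CCCCC/C=C\C[C@@]1(O)C=C(Cl)C(=O)/C1=C/C=C/CCCC(=O)OC | intermediate
25 | methyl (5E,7E)-7-{(2R)-2-acetoxy-4-chloro-2-[(Z)-oct-2-en-1-yl]-5-oxocyclopent-3-en-1-ylidene}hept-5-enoate | CCCCC/C=C\C[C@@]1(OC(C)=O)C=C(Cl)C(=O)/C1=C/C=C/CCCC(=O)OC | target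

**Step count and risks**

Total step count: 17. Longest linear sequence: 16 steps (steps 1–12 and 14–17, from 1); step 13 is a one-step branch.

Steps most likely to fail:

Step 8. What may go wrong: insufficient facial discrimination in C11–C12 bond formation on this all-aliphatic substrate, or base-induced side reactions of 10 (aldol closure from the C13 enolate, opening of the dioxolane by beta-elimination) outrunning the carbene cycle. The fallback sets out from 10 and returns at 11. The ring is closed without any base by reductive ketyl–carbonyl (pinacol) cyclisation with SmI2 in THF/t-BuOH at −78 °C, which should give racemic cis-8-[(Z)-oct-2-en-1-yl]-1,4-dioxaspiro[4.4]nonane-7,8-diol F1. Oxidation of its secondary alcohol (SO3·pyridine, DMSO, i-Pr2NEt) gives racemic 8-hydroxy-8-[(Z)-oct-2-en-1-yl]-1,4-dioxaspiro[4.4]nonan-7-one F2. The enantiomers are separated by preparative chromatography on a polysaccharide chiral phase, and the (S)-enantiomer is 11.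

Step 15. What may go wrong: poor geometric control in the E1cB loss of the mesylate, so that a large share of the 7Z alkylidene forms beside the 7E isomer. The fallback sets out from 21 and returns at 23. Thermodynamic equilibration replaces kinetic control: the elimination is run as before, and methyl (5E,7Z)-7-{(2R)-2-[(tert-butyldimethylsilyl)oxy]-4-chloro-2-[(Z)-oct-2-en-1-yl]-5-oxocyclopent-3-en-1-ylidene}hept-5-enoate F3 is separated by chromatography. It is then equilibrated with catalytic I2 in CH2Cl2 under visible light, a known way to interconvert the geometric isomers of conjugated dienones. A low iodine loading and short exposure are used because the isolated C14=C15 alkene reacts far more slowly than the dienone. 23 is taken from the mixture and the remaining F3 is recycled.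

Step 12. What may go wrong: hydride attack on the chlorinated vinylogous ester that is not cleanly 1,2 (conjugate addition at C9 with loss of methoxide, or loss of chlorine), and slow hydrolysis of the electron-poor chloro enol ether. The fallback sets out from 13 and returns at 16; the transposition is done before chlorination. Reduction of 13 with i-Bu2AlH gives (5S)-5-[(tert-butyldimethylsilyl)oxy]-3-methoxy-5-[(Z)-oct-2-en-1-yl]cyclopent-2-en-1-ol F4, which is hydrolysed without isolation (1 M HCl, THF) to (S)-4-[(tert-butyldimethylsilyl)oxy]-4-[(Z)-oct-2-en-1-yl]cyclopent-2-en-1-one F5. Nucleophilic epoxidation (H2O2, NaOH, MeOH, 0 °C) touches only the enone and gives (4S)-4-[(tert-butyldimethylsilyl)oxy]-4-[(Z)-oct-2-en-1-yl]-6-oxabicyclo[3.1.0]hexan-2-one F6. Opening of this epoxy ketone at C10 by chloride with loss of water (HCl in THF), the known conversion of alpha,beta-epoxy ketones into alpha-chloro enones, gives 16.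

Further compounds

F1 | step 8 | cis-8-[(Z)-oct-2-en-1-yl]-1,4-dioxaspiro[4.4]nonane-7,8-diol (racemic; one enantiomer drawn) | CCCCC/C=C\C[C@@]1(O)[C@H](O)CC2(OCCO2)C1
F2 | step 8 | 8-hydroxy-8-[(Z)-oct-2-en-1-yl]-1,4-dioxaspiro[4.4]nonan-7-one (racemic) | CCCCC/C=C\CC1(O)C(=O)CC2(OCCO2)C1
F3 | step 15 | methyl (5E,7Z)-7-{(2R)-2-[(tert-butyldimethylsilyl)oxy]-4-chloro-2-[(Z)-oct-2-en-1-yl]-5-oxocyclopent-3-en-1-ylidene}hept-5-enoate | CCCCC/C=C\C[C@@]1(O[Si](C)(C)C(C)(C)C)C=C(Cl)C(=O)/C1=C\C=C\CCCC(=O)OC
F4 | step 12 | (5S)-5-[(tert-butyldimethylsilyl)oxy]-3-methoxy-5-[(Z)-oct-2-en-1-yl]cyclopent-2-en-1-ol (both C1 epimers) | CCCCC/C=C\C[C@@]1(O[Si](C)(C)C(C)(C)C)C(O)C=C(OC)C1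
F5 | step 12 | (S)-4-[(tert-butyldimethylsilyl)oxy]-4-[(Z)-oct-2-en-1-yl]cyclopent-2-en-1-one | CCCCC/C=C\C[C@@]1(O[Si](C)(C)C(C)(C)C)C=CC(=O)C1
F6 | step 12 | (4S)-4-[(tert-butyldimethylsilyl)oxy]-4-[(Z)-oct-2-en-1-yl]-6-oxabicyclo[3.1.0]hexan-2-one (epoxide diastereomers) | CCCCC/C=C\C[C@@]1(O[Si](C)(C)C(C)(C)C)C2OC2C(=O)C1
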